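Abbreviations: prenyl = 3-methylbut-2-en-1-yl; MOM = methoxymethyl; SEM = 2-(trimethylsilyl)ethoxymethyl. Ring A is numbered A1 (ester carbon attached) to A6 (ether oxygen attached); ring B is numbered B1 (carbonyl next to the ether carbon), B2 (ether), B3 (OMe), B4 (carbonyl), B5 and B6 (prenyl).

## Structural features

Atrovirinone is an achiral diaryl ether of two six-membered carbocycles. Ring A is a methyl benzoate with hydroxyls on A2 and A4 and the ether oxygen on A6. Ring B is a fully substituted 1,4-benzoquinone with carbonyls on B1 and B4, the ether oxygen on B2, a methoxy group on B3 and prenyl groups on B5 and B6. There is no stereocentre and no configurational double bond, so the problem is regiochemistry on a hexasubstituted ring and functional-group tolerance. The quinone is a vinylogous ester whose aryloxy group can be displaced by alkoxides, and its hydroquinone form is air-sensitive. The prenyl groups do not tolerate peracids, halogens, hydrogenation or strong acid next to a free phenol. The real difficulty is ring B, where six substituents must stand in a fixed order, together with an ether bridge whose two carbons each carry two ortho substituents. The feature used is that the ester carbon on A1 and the oxygen on B1 are both ortho to the bridge A6–O–B2. A bond from that acyl carbon to B1 closes a pyranone, giving a xanthone in which the B4 oxygen is para to B1. Oxygen can then be inserted into the acyl–B1 bond under the guidance of the B4 phenoxide, and the resulting seven-membered lactone opens with methanol to exactly the ester and hydroquinone of the target.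

## Logic of the disconnections

**19 ⇒ 18.** Two acetal O–CH2 bonds are added to the A2 and A4 oxygens. Ring A must be capped while peroxide and methoxide act, because a ring A phenoxide would raise the migratory aptitude of ring A and deactivate the carbonyl groups. There is no skeletal gain; the gain is chemoselectivity. The forward step must remove two acetals from a quinone without a nucleophilic solvent that could displace the aryloxy group and without acid strong enough to cyclise prenyl groups.

**18 ⇒ 17 ⇒ 16.** The quinone is taken back to the hydroquinone 17. Then the ester O–CH3 bond is cut and the acyl carbon is joined to the B1 oxygen. This puts the ester and the B1 oxygen into one functional group and stores the air-sensitive hydroquinone as a mono-ester. The open ether becomes a tricycle of fixed regiochemistry. Forward, methoxide must attack only the acyl carbon, air must be excluded until the mixture is neutral, and the oxidant must act on the hydroquinone alone.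

**16 ⇒ 14 (key).** The bond between the lactone oxygen and B1 is cut and the acyl carbon is bonded directly to B1. Ring B loses one of its four oxygens and the seven-membered lactone contracts to the six-membered ketone ring of 14, a class with reliable syntheses. The B4 hydroxyl, para to B1, is the handle for the return. Forward, a nucleophilic peroxide must add to a hindered, deactivated carbonyl, ring B and not ring A must migrate, the alkenes must survive, and the lactone must outlive the reagent.

**14 ⇒ 13.** The B4 hydroxyl is masked as a SEM ether. It must not be a phenoxide during the base-mediated ring closure. The silyl ether that would be the obvious choice does not survive that base, so a SEM ether is used. Forward, fluoride must cleave it without touching the MOM ethers.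

**13 ⇒ 12.** The bond between the ring A oxygen and B2 is cut, leaving a phenol on ring A and a methoxy group on B2. Forward this is an intramolecular substitution ortho to the ketone, so the crowded ether is never made intermolecularly. The tricycle opens to a benzophenone. The demand is exactly one free ortho phenol on ring A, a leaving group on B2 and no phenoxide on ring B.

**12 ⇒ 11 ⇒ 10 ⇒ 6 + 9 (9 ⇐ 8 ⇐ 7).** The phenol is capped again, the ketone is taken back to the carbinol, and the bond between the carbinol carbon and ring A is cut. Ring A becomes the symmetric aryllithium 9, available by lithiation of 8, which is one step from 7. The aldehyde 6 is the best acceptor for a crowded nucleophile. The molecule splits into two halves of similar size. The demands are an addition between two doubly ortho-substituted partners, an oxidation that spares alkenes, and later the release of only one of two equivalent ortho acetals.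

**6 ⇒ 5.** The O–CH3 bonds on the B2 and B3 oxygens are cut, because both oxygens must be free phenols at the end of the preceding rearrangement. Forward, methylation must be exhaustive, including the hydrogen-bonded hydroxyl.

**5 ⇒ 4.** The ring–CH2 bonds at B5 and B6 are cut and each prenyl group is returned to the oxygen para to it (B5 to the B2 oxygen, B6 to the B3 oxygen). Both positions are para to an oxygen whose ortho positions are occupied, so a Claisen–Cope sequence can deliver unrearranged prenyl groups without organometallics or halogens. Two C–C bonds are traded for two ether bonds. The demand is two consecutive [3,3] shifts per group without loss of isoprene or of the formyl group, and a non-migrating group on the B4 oxygen.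

**4 ⇒ 2 + 3; 2 ⇒ 1.** The two allylic O–CH2 bonds and then the SEM O–CH2 bond are cut. Compound 1 already holds the three oxygens of ring B and the future carbonyl carbon, and its 4-hydroxyl is the most acidic. All materials are then commercial. The demand is regioselective mono-alkylation of 1.

## Other disconnections considered

**Alternative 1:** The cut goes through ring A (bonds A1–A2 and A5–A6), so ring A is built last on an alkyne that already carries the ester and the ring B aryloxy group.
- Forward key step: the ynoate A1 is heated with Chan's diene A2. The methylene end of the diene bonds to the aryloxy-bearing β-carbon and the ketene acetal carbon to the α-carbon. Loss of methanol would give the resorcinol ester A3.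
- In its favour: both partners agree on one regiochemistry, the reaction class is known, ring A appears with free hydroxyls, and ring B stays as a bis-silyl hydroquinone, so the end game is only desilylation and oxidation.
- Against it here: A1 is an ynol ether that must be made from a hexasubstituted phenol flanked by two oxygens. Its β-oxygen makes it a sluggish push–pull dienophile, so long heating of a labile diene is likely. The phenol behind A1 already needs all four ring B oxygens differentiated, so the B1 oxygen must be solved separately.
- Comparison: on mechanism it is better than the chosen plan, because its key step is a known type. On the end game it is also better, since no acid touches the quinone. On structure the chosen plan is stronger, because it makes the hindered ether intramolecularly and takes the B1 oxygen from the same ketone that templates the ether. Step counts should be about equal once ring B for A1 is included.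

**Alternative 2:** The ether bond A6–O and the bond from A1 to the carboxyl carbon are cut together; ring A enters as an aryne.
- Forward key step: fluoride releases the aryne from the silyl triflate A4. The phenoxide of A5 adds to the aryne carbon remote from the neighbouring MOM ether, and carbon dioxide traps the resulting aryl anion to give the acid A6.
- In its favour: it is the most convergent plan, and the ring A pattern follows from the known polarisation of 3-alkoxyarynes. Ring A needs no desymmetrisation of two equal ortho oxygens, which is better than step 8 of the chosen route.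
- Against it: the aryl anion can be protonated by unionised phenol faster than it meets carbon dioxide, giving the ether without the carboxyl group. The nucleophile is a doubly ortho-substituted phenoxide. Ring B is then a trimethoxyarene from which exactly two methyl groups must be removed oxidatively in the presence of two prenyl groups, with an ortho-quinone as the competing outcome.
- Comparison: it is equal in needing a final MOM removal and a separately built four-oxygen ring B phenol. It is better in convergence, and its steps have closer analogy than the chosen key step. It is weaker at the end, where the chosen plan oxidises a free hydroquinone with Ag2O under neutral conditions.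

**Alternative 3:** The cut is in the side chains: both bonds between benzylic CH2 and alkene CH are broken, so the prenyl groups are grown last from two ring methyl groups.
- Forward key step: the bis(bromomethyl) compound A7 couples twice with the stannane A8 under Pd(PPh3)4 (zerovalent palladium) to give the tetraacetate A9.
- In its favour: no prenyl group has to survive ether formation or redox changes, so robust and even acidic methods become usable earlier. Coupling of benzylic bromides with alkenylstannanes is established. On both counts it is better than the chosen plan.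
- Against it: A7 needs twofold radical bromination of adjacent methyl groups while ring A has two free activated positions. Two neighbouring benzylic palladium sites invite cyclisation or reduction. Removing four acetates in basic methanol exposes the emerging quinone to methoxide. Stoichiometric tin must be removed. The ether and the four ring B oxygens still require an intermolecular union of two crowded partners.
- Comparison: it is better on prenyl safety and on precedent, and equal on the final oxidation. The chosen plan should be shorter, because ring B needs only three oxygens and both prenyl groups come from prenyl bromide in one rearrangement.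

Key step: step 11

Remarks on the chemistry:
- The only stereocentre on the route is the carbinol carbon of 10, formed racemic and erased in step 7.
- The structures of the key-step precursor and product were re-derived atom by atom and no error was found; the map is xanthone C8a = B1, C10a = B2, C5 = B3, C6 = B4, C7 = B5, C8 = B6.
- Compounds 1, 3, 7, SEMCl and MOMCl are assumed to be purchased.

## Route

Step 1
Reactants: 1 2,3,4-trihydroxybenzaldehyde
Product: 2 2,3-dihydroxy-4-{[2-(trimethylsilyl)ethoxy]methoxy}benzaldehyde
Conditions: SEMCl (1.05 equiv), i-Pr2NEt (1.2 equiv), CH2Cl2–DMF, −20 → 0 °C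
Reagents that add atoms: 2-(trimethylsilyl)ethoxymethyl chloride (SEMCl), C[Si](C)(C)CCOCCl
Why: Williamson-type O-alkylation of the most acidic phenol: the 4-hydroxyl is para to the formyl group and is ionised first, the 2-hydroxyl is held in a hydrogen bond to the aldehyde and the 3-hydroxyl is the least acidic, so one equivalent of chloride at low temperature should stop at the 4-ether.

Step 2
Reactants: 2 2,3-dihydroxy-4-{[2-(trimethylsilyl)ethoxy]methoxy}benzaldehyde; 3 prenyl bromide (1-bromo-3-methylbut-2-ene)
Product: 4 2,3-bis[(3-methylbut-2-en-1-yl)oxy]-4-{[2-(trimethylsilyl)ethoxy]methoxy}benzaldehyde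
Conditions: 3 (2.5 equiv), K2CO3, DMF, Ar, rt → 50 °C
Reagents that add atoms: prenyl bromide 3, CC(C)=CCBr
Why: Williamson etherification of both remaining phenols in a dipolar aprotic solvent, which favours O- over C-alkylation; gentle warming brings in the hydrogen-bonded 2-hydroxyl, and SEM ether and aldehyde are inert to K2CO3.

Step 3
Reactants: 4 2,3-bis[(3-methylbut-2-en-1-yl)oxy]-4-{[2-(trimethylsilyl)ethoxy]methoxy}benzaldehyde
Product: 5 2,3-dihydroxy-5,6-bis(3-methylbut-2-en-1-yl)-4-{[2-(trimethylsilyl)ethoxy]methoxy}benzaldehyde
Conditions: PhNEt2 (degassed), 180 °C, Ar, sealed tube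
Reagents that add atoms: none
Why: Twofold para-Claisen (Claisen then Cope) rearrangement: each prenyl ether has both ortho positions occupied, so the first [3,3] shift gives an ortho-dienone that cannot aromatise and a second [3,3] shift carries the group, again as an unrearranged prenyl unit, to the free para position (oxygen on C2 to C5, oxygen on C3 to C6), where enolisation restores the arene; the SEM ether cannot migrate and so blocks an ortho shift from the C4 oxygen.

Step 4
Reactants: 5 2,3-dihydroxy-5,6-bis(3-methylbut-2-en-1-yl)-4-{[2-(trimethylsilyl)ethoxy]methoxy}benzaldehyde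
Product: 6 2,3-dimethoxy-5,6-bis(3-methylbut-2-en-1-yl)-4-{[2-(trimethylsilyl)ethoxy]methoxy}benzaldehyde
Conditions: MeI (4 equiv), K2CO3, DMF, 40 °C
Reagents that add atoms: iodomethane, CI
Why: Exhaustive Williamson methylation of the catechol; solvent and slight warming overcome the hydrogen bond of the 2-hydroxyl, whose methyl ether becomes the leaving group of step 9.

Step 5
Reactants: 7 phloroglucinol (benzene-1,3,5-triol)
Product: 8 1,3,5-tris(methoxymethoxy)benzene
Conditions: MOMCl (3.6 equiv), i-Pr2NEt, DMF, 0 °C → rt
Reagents that add atoms: chloromethyl methyl ether (MOMCl), COCCl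
Why: Threefold O-alkylation with an α-chloro ether; the MOM ethers direct the lithiation of step 6, are inert to base, organolithium and alkaline peroxide, and come off in mild acid.

Step 6
Reactants: 8 1,3,5-tris(methoxymethoxy)benzene; 6 2,3-dimethoxy-5,6-bis(3-methylbut-2-en-1-yl)-4-{[2-(trimethylsilyl)ethoxy]methoxy}benzaldehyde
Product: 10 [2,3-dimethoxy-5,6-bis(3-methylbut-2-en-1-yl)-4-{[2-(trimethylsilyl)ethoxy]methoxy}phenyl][2,4,6-tris(methoxymethoxy)phenyl]methanol (racemic), via 2,4,6-tris(methoxymethoxy)phenyllithium 9 (not isolated)
Conditions: 8 (1.3 equiv), n-BuLi (1.2 equiv), THF, 0 °C → rt; then 6, −78 → 0 °C; H2O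
Reagents that add atoms: none
Why: Directed ortho-lithiation between two MOM ethers of the symmetric arene gives a single aryllithium, which adds to the aldehyde at low temperature faster than it deprotonates benzylic positions; a deficit of n-BuLi leaves no alkyllithium, and the carbinol stereocentre is formed racemic and erased in step 7.

Step 7
Reactants: 10 [2,3-dimethoxy-5,6-bis(3-methylbut-2-en-1-yl)-4-{[2-(trimethylsilyl)ethoxy]methoxy}phenyl][2,4,6-tris(methoxymethoxy)phenyl]methanol
Product: 11 [2,3-dimethoxy-5,6-bis(3-methylbut-2-en-1-yl)-4-{[2-(trimethylsilyl)ethoxy]methoxy}phenyl][2,4,6-tris(methoxymethoxy)phenyl]methanone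
Conditions: Dess–Martin periodinane (1.3 equiv), NaHCO3, CH2Cl2, 0 °C → rt
Reagents that add atoms: none
Why: Dess–Martin oxidation of a secondary diaryl carbinol under buffered, non-acidic conditions that spare the electron-rich arenes, the acetal ethers and the trisubstituted alkenes.

Step 8
Reactants: 11 [2,3-dimethoxy-5,6-bis(3-methylbut-2-en-1-yl)-4-{[2-(trimethylsilyl)ethoxy]methoxy}phenyl][2,4,6-tris(methoxymethoxy)phenyl]methanone
Product: 12 [2-hydroxy-4,6-bis(methoxymethoxy)phenyl][2,3-dimethoxy-5,6-bis(3-methylbut-2-en-1-yl)-4-{[2-(trimethylsilyl)ethoxy]methoxy}phenyl]methanone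
Conditions: HCl (0.2 equiv), MeOH–THF (1:1), 0 °C → rt, stopped when 11 is consumed
Reagents that add atoms: none
Why: Acid-catalysed acetal exchange: only an ortho MOM ether of ring A is assisted by the neighbouring ketone, and once one phenol is free its hydrogen bond to the carbonyl withdraws that assistance from the second, so the reaction should stop at the mono-phenol; the para MOM ether and the SEM ether, both remote from the carbonyl, react more slowly.

Step 9
Reactants: 12 [2-hydroxy-4,6-bis(methoxymethoxy)phenyl][2,3-dimethoxy-5,6-bis(3-methylbut-2-en-1-yl)-4-{[2-(trimethylsilyl)ethoxy]methoxy}phenyl]methanone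
Product: 13 5-methoxy-1,3-bis(methoxymethoxy)-7,8-bis(3-methylbut-2-en-1-yl)-6-{[2-(trimethylsilyl)ethoxy]methoxy}-9H-xanthen-9-one
Conditions: Cs2CO3 (2 equiv), DMF, 90 °C, Ar
Reagents that add atoms: none
Why: Intramolecular nucleophilic aromatic substitution (addition–elimination): the ring A phenoxide attacks the ring B carbon ortho to the ketone and expels methoxide through a ketone-stabilised Meisenheimer intermediate, closing the six-membered pyranone; the base-stable SEM ether keeps the para oxygen from becoming a phenoxide that would switch off the activation.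

Step 10
Reactants: 13 5-methoxy-1,3-bis(methoxymethoxy)-7,8-bis(3-methylbut-2-en-1-yl)-6-{[2-(trimethylsilyl)ethoxy]methoxy}-9H-xanthen-9-one
Product: 14 6-hydroxy-5-methoxy-1,3-bis(methoxymethoxy)-7,8-bis(3-methylbut-2-en-1-yl)-9H-xanthen-9-one
Conditions: n-Bu4NF (5 equiv), THF–DMPU, 60 °C; aq NH4Cl
Reagents that add atoms: none
Why: Fluoride attacks silicon and the SEM group fragments to fluorotrimethylsilane, ethene and formaldehyde, releasing a phenoxide that leaves easily because it is para to the ketone; MOM ethers and alkenes are inert to fluoride.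

Step 11
Reactants: 14 6-hydroxy-5-methoxy-1,3-bis(methoxymethoxy)-7,8-bis(3-methylbut-2-en-1-yl)-9H-xanthen-9-one
Product: 16 7-hydroxy-6-methoxy-1,3-bis(methoxymethoxy)-8,9-bis(3-methylbut-2-en-1-yl)-11H-dibenzo[b,e][1,4]dioxepin-11-one (depsidone), via peroxy hemiketal 15 (not isolated)
Conditions: 30% aq H2O2 (4 equiv), LiOH·H2O (2.5 equiv), THF–H2O (3:1), 0 °C → rt, Ar; then aq Na2SO3, pH 6 phosphate buffer
Reagents that add atoms: hydrogen peroxide, OO
Why: Proposed new method: LiOH ionises the C6 hydroxyl and forms LiOOH, whose anion adds to the C9 carbonyl to give the peroxy hemiketal 15, helped by lithium chelation between the carbonyl and the peri MOM oxygen. Electron push from the phenoxide, which is para to C8a, then drives a 1,2-shift of C8a from C9 to the proximal peroxide oxygen with loss of hydroxide, as in the migration step of a Dakin oxidation. The closest known reactions are the Dakin oxidation of para-hydroxyaryl aldehydes and ketones and the Baeyer–Villiger oxidation of diaryl ketones; a xanthone carbonyl, flanked by two peri substituents and deactivated by two ether oxygens, has no laboratory precedent as a substrate. The seven-membered dioxepinone arises by one-atom ring expansion of the pyranone (oxygen insertion into the C9–C8a bond) and not by an exo or endo cyclisation. No stereocentre is formed. The step needs migration of ring B and not ring A, which is secured by having the only phenoxide on ring B para to the migrating carbon while both ring A oxygens are MOM ethers that cannot ionise. It also needs an oxidant that spares the two trisubstituted alkenes, and hydroperoxide anion is nucleophilic and does not epoxidise unactivated alkenes as a peracid would. The lactone carbonyl of 16 has two ortho substituents and should resist perhydrolysis at 0 °C, and the reductive quench and buffering before exposure to air protect the hydroquinone mono-ester.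

Step 12
Reactants: 16 7-hydroxy-6-methoxy-1,3-bis(methoxymethoxy)-8,9-bis(3-methylbut-2-en-1-yl)-11H-dibenzo[b,e][1,4]dioxepin-11-one
Product: 18 methyl 2-{[2-methoxy-4,5-bis(3-methylbut-2-en-1-yl)-3,6-dioxocyclohexa-1,4-dien-1-yl]oxy}-4,6-bis(methoxymethoxy)benzoate, via hydroquinone 17 (not isolated)
Conditions: NaOMe (3 equiv), degassed MeOH–THF, 0 °C, Ar; AcOH (3 equiv); evaporate; Ag2O (3 equiv), MgSO4, Et2O, rt
Reagents that add atoms: methanol, CO (supplied as sodium methoxide, C[O-].[Na+])
Why: Methoxide opens the seven-membered aryl ester at the acyl carbon (transesterification) to the methyl ester and the hydroquinone 17; after neutralisation Ag2O dehydrogenates the electron-rich hydroquinone to the para-quinone under neutral conditions, so the quinone never meets methoxide, which would displace its aryloxy group; ring A, the MOM ethers and the alkenes are inert to Ag2O.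

Step 13
Reactants: 18 methyl 2-{[2-methoxy-4,5-bis(3-methylbut-2-en-1-yl)-3,6-dioxocyclohexa-1,4-dien-1-yl]oxy}-4,6-bis(methoxymethoxy)benzoate
Product: 19 atrovirinone, methyl 2,4-dihydroxy-6-{[2-methoxy-4,5-bis(3-methylbut-2-en-1-yl)-3,6-dioxocyclohexa-1,4-dien-1-yl]oxy}benzoate
Conditions: NaHSO4·SiO2, CH2Cl2, rt
Reagents that add atoms: none
Why: Acid-catalysed hydrolysis of the two phenolic MOM acetals on a solid acid in a non-nucleophilic solvent; no alcohol is present that could exchange with the aryloxy group of the quinone, no free phenol stands next to a prenyl group, and the methyl ester is stable.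

## Compound list

1 | 2,3,4-trihydroxybenzaldehyde | O=Cc1ccc(O)c(O)c1O | starting material
2 | 2,3-dihydroxy-4-{[2-(trimethylsilyl)ethoxy]methoxy}benzaldehyde | O=Cc1ccc(OCOCC[Si](C)(C)C)c(O)c1O | intermediate
3 | prenyl bromide (1-bromo-3-methylbut-2-ene) | CC(C)=CCBr | starting material
4 | 2,3-bis[(3-methylbut-2-en-1-yl)oxy]-4-{[2-(trimethylsilyl)ethoxy]methoxy}benzaldehyde | O=Cc1ccc(OCOCC[Si](C)(C)C)c(OCC=C(C)C)c1OCC=C(C)C | intermediate
5 | 2,3-dihydroxy-5,6-bis(3-methylbut-2-en-1-yl)-4-{[2-(trimethylsilyl)ethoxy]methoxy}benzaldehyde | O=Cc1c(CC=C(C)C)c(CC=C(C)C)c(OCOCC[Si](C)(C)C)c(O)c1O | intermediate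
6 | 2,3-dimethoxy-5,6-bis(3-methylbut-2-en-1-yl)-4-{[2-(trimethylsilyl)ethoxy]methoxy}benzaldehyde | O=Cc1c(CC=C(C)C)c(CC=C(C)C)c(OCOCC[Si](C)(C)C)c(OC)c1OC | intermediate
7 | phloroglucinol (benzene-1,3,5-triol) | Oc1cc(O)cc(O)c1 | starting material
8 | 1,3,5-tris(methoxymethoxy)benzene | COCOc1cc(OCOC)cc(OCOC)c1 | intermediate
9 | 2,4,6-tris(methoxymethoxy)phenyllithium | [Li]c1c(OCOC)cc(OCOC)cc1OCOC | intermediate
10 | [2,3-dimethoxy-5,6-bis(3-methylbut-2-en-1-yl)-4-{[2-(trimethylsilyl)ethoxy]methoxy}phenyl][2,4,6-tris(methoxymethoxy)phenyl]methanol (racemic) | OC(c1c(OCOC)cc(OCOC)cc1OCOC)c1c(CC=C(C)C)c(CC=C(C)C)c(OCOCC[Si](C)(C)C)c(OC)c1OC | intermediate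
11 | [2,3-dimethoxy-5,6-bis(3-methylbut-2-en-1-yl)-4-{[2-(trimethylsilyl)ethoxy]methoxy}phenyl][2,4,6-tris(methoxymethoxy)phenyl]methanone | O=C(c1c(OCOC)cc(OCOC)cc1OCOC)c1c(CC=C(C)C)c(CC=C(C)C)c(OCOCC[Si](C)(C)C)c(OC)c1OC | intermediate
12 | [2-hydroxy-4,6-bis(methoxymethoxy)phenyl][2,3-dimethoxy-5,6-bis(3-methylbut-2-en-1-yl)-4-{[2-(trimethylsilyl)ethoxy]methoxy}phenyl]methanone | O=C(c1c(O)cc(OCOC)cc1OCOC)c1c(CC=C(C)C)c(CC=C(C)C)c(OCOCC[Si](C)(C)C)c(OC)c1OC | intermediate
13 | 5-methoxy-1,3-bis(methoxymethoxy)-7,8-bis(3-methylbut-2-en-1-yl)-6-{[2-(trimethylsilyl)ethoxy]methoxy}-9H-xanthen-9-one | O=C1c2c(OCOC)cc(OCOC)cc2Oc2c(OC)c(OCOCC[Si](C)(C)C)c(CC=C(C)C)c(CC=C(C)C)c21 | intermediate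
14 | 6-hydroxy-5-methoxy-1,3-bis(methoxymethoxy)-7,8-bis(3-methylbut-2-en-1-yl)-9H-xanthen-9-one | O=C1c2c(OCOC)cc(OCOC)cc2Oc2c(OC)c(O)c(CC=C(C)C)c(CC=C(C)C)c21 | intermediate
15 | 9-hydroperoxy-5-methoxy-1,3-bis(methoxymethoxy)-7,8-bis(3-methylbut-2-en-1-yl)-9H-xanthene-6,9-diol (present as its lithium salt) | OOC1(O)c2c(OCOC)cc(OCOC)cc2Oc2c(OC)c(O)c(CC=C(C)C)c(CC=C(C)C)c21 | intermediate
16 | 7-hydroxy-6-methoxy-1,3-bis(methoxymethoxy)-8,9-bis(3-methylbut-2-en-1-yl)-11H-dibenzo[b,e][1,4]dioxepin-11-one | O=C1Oc2c(CC=C(C)C)c(CC=C(C)C)c(O)c(OC)c2Oc2cc(OCOC)cc(OCOC)c21 | intermediate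
17 | methyl 2-[2,5-dihydroxy-6-methoxy-3,4-bis(3-methylbut-2-en-1-yl)phenoxy]-4,6-bis(methoxymethoxy)benzoate | COC(=O)c1c(OCOC)cc(OCOC)cc1Oc1c(OC)c(O)c(CC=C(C)C)c(CC=C(C)C)c1O | intermediate
18 | methyl 2-{[2-methoxy-4,5-bis(3-methylbut-2-en-1-yl)-3,6-dioxocyclohexa-1,4-dien-1-yl]oxy}-4,6-bis(methoxymethoxy)benzoate | COC(=O)c1c(OCOC)cc(OCOC)cc1OC1=C(OC)C(=O)C(CC=C(C)C)=C(CC=C(C)C)C1=O | intermediate
19 | atrovirinone, methyl 2,4-dihydroxy-6-{[2-methoxy-4,5-bis(3-methylbut-2-en-1-yl)-3,6-dioxocyclohexa-1,4-dien-1-yl]oxy}benzoate | COC(=O)c1c(O)cc(O)cc1OC1=C(OC)C(=O)C(CC=C(C)C)=C(CC=C(C)C)C1=O | target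

## Step count and least certain steps

Total step count: 13. Longest linear sequence: 12 steps (1 to 19 through steps 1–4 and 6–13); step 5 is the one-step branch to 8.

**Step 11 (key step, labelled Proposed new method).**
- What may go wrong: hydroperoxide may fail to add to a carbonyl that is deactivated by the para phenoxide and two ether oxygens and shielded by two peri substituents, so 14 would be returned. If the shift does occur, perhydrolysis of the lactone could follow, with oxidation of the freed hydroquinone to a quinone that alkaline peroxide would epoxidise. Partial migration of ring A is the third possibility.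
- Fallback (known chemistry): the Dakin oxidation is moved to the aldehyde level, where it is a textbook reaction, and the ether is made by palladium-catalysed C–O coupling. It sets out from 5 and comes back at 17.
- From 5, the dianion (NaH, 2.1 equiv, DMF, 0 °C) is methylated with one equivalent of MeI at the more basic, non-chelated 3-oxygen to give 2-hydroxy-3-methoxy-5,6-bis(3-methylbut-2-en-1-yl)-4-{[2-(trimethylsilyl)ethoxy]methoxy}benzaldehyde F1.
- Separately, methyl 2,4,6-trihydroxybenzoate F2 is treated with two equivalents of MOMCl and i-Pr2NEt to give methyl 2-hydroxy-4,6-bis(methoxymethoxy)benzoate F3, in which the hydroxyl hydrogen-bonded to the ester stays free. Tf2O and pyridine then give methyl 2,4-bis(methoxymethoxy)-6-{[(trifluoromethyl)sulfonyl]oxy}benzoate F4.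
- Coupling of F1 with F4 (Pd(OAc)2, t-BuXPhos, K3PO4, toluene, 100 °C) should give methyl 2-[6-formyl-2-methoxy-4,5-bis(3-methylbut-2-en-1-yl)-3-{[2-(trimethylsilyl)ethoxy]methoxy}phenoxy]-4,6-bis(methoxymethoxy)benzoate F5.
- n-Bu4NF removes the SEM group to give methyl 2-[6-formyl-3-hydroxy-2-methoxy-4,5-bis(3-methylbut-2-en-1-yl)phenoxy]-4,6-bis(methoxymethoxy)benzoate F6, a para-hydroxybenzaldehyde. Its ordinary Dakin oxidation (H2O2, NaOH, THF–H2O, 0 °C, the aryl formate being hydrolysed in the flask) gives 17, which is oxidised with Ag2O as in step 12.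

**Step 3.**
- What may go wrong: thermal cleavage of a prenyl ether with loss of isoprene may compete with rearrangement. The formyl group may be lost from the ortho-dienone formed at C1. The second migration may stall.
- Fallback: the two migrations are separated and the carbonyl-flanked ether is rearranged under chelation catalysis. It sets out from 2 and comes back at 6.
- The dianion of 2 (NaH, 2.1 equiv) is alkylated with one equivalent of 3 at the 3-oxygen to give 2-hydroxy-3-[(3-methylbut-2-en-1-yl)oxy]-4-{[2-(trimethylsilyl)ethoxy]methoxy}benzaldehyde F7.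
- A single thermal para-Claisen rearrangement gives 2,3-dihydroxy-6-(3-methylbut-2-en-1-yl)-4-{[2-(trimethylsilyl)ethoxy]methoxy}benzaldehyde F8.
- Selective methylation of the 3-oxygen through the dianion gives 2-hydroxy-3-methoxy-6-(3-methylbut-2-en-1-yl)-4-{[2-(trimethylsilyl)ethoxy]methoxy}benzaldehyde F9.
- Alkylation with 3 and K2CO3 gives 3-methoxy-6-(3-methylbut-2-en-1-yl)-2-[(3-methylbut-2-en-1-yl)oxy]-4-{[2-(trimethylsilyl)ethoxy]methoxy}benzaldehyde F10.
- Eu(fod)3, which chelates the aldehyde and ether oxygens, should bring about the second para-Claisen rearrangement at about 80 °C to give 2-hydroxy-3-methoxy-5,6-bis(3-methylbut-2-en-1-yl)-4-{[2-(trimethylsilyl)ethoxy]methoxy}benzaldehyde F1. Methylation (MeI, K2CO3) gives 6.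

**Step 9.**
- What may go wrong: substitution may be too slow on a ring that carries three donor oxygens and two alkyl groups and is twisted out of conjugation with the ketone. Forcing conditions could then strip an acetal and create a phenoxide that stops the reaction.
- Fallback: methoxide is replaced by a far better leaving group. It sets out from 5 and comes back at 13.
- Compound 5 is converted as above into 2-hydroxy-3-methoxy-5,6-bis(3-methylbut-2-en-1-yl)-4-{[2-(trimethylsilyl)ethoxy]methoxy}benzaldehyde F1.
- Tf2O and pyridine give 2-formyl-6-methoxy-3,4-bis(3-methylbut-2-en-1-yl)-5-{[2-(trimethylsilyl)ethoxy]methoxy}phenyl trifluoromethanesulfonate F11.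
- Addition of 9 at −78 °C gives the racemic carbinol 2-{hydroxy[2,4,6-tris(methoxymethoxy)phenyl]methyl}-6-methoxy-3,4-bis(3-methylbut-2-en-1-yl)-5-{[2-(trimethylsilyl)ethoxy]methoxy}phenyl trifluoromethanesulfonate F12.
- Dess–Martin oxidation gives the ketone 6-methoxy-3,4-bis(3-methylbut-2-en-1-yl)-2-[2,4,6-tris(methoxymethoxy)benzoyl]-5-{[2-(trimethylsilyl)ethoxy]methoxy}phenyl trifluoromethanesulfonate F13.
- Catalytic HCl in MeOH frees one ortho phenol to give 2-[2-hydroxy-4,6-bis(methoxymethoxy)benzoyl]-6-methoxy-3,4-bis(3-methylbut-2-en-1-yl)-5-{[2-(trimethylsilyl)ethoxy]methoxy}phenyl trifluoromethanesulfonate F14.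
- K2CO3 in DMF at 40 °C should close the ring with loss of triflate to give 13.

**Step 13.**
- What may go wrong: acid-catalysed addition–elimination of water or methanol at the quinone carbon that bears the aryloxy group would cut off ring A. Protonation of a prenyl alkene is the other risk.
- Fallback: the order of the last events is changed so that acid never meets the quinone. It sets out from 17 and comes back at 19.
- After the methanolysis of step 12 and neutralisation, 17 is treated with HCl (1 M) in degassed MeOH at rt under argon to give methyl 2-[2,5-dihydroxy-6-methoxy-3,4-bis(3-methylbut-2-en-1-yl)phenoxy]-4,6-dihydroxybenzoate F15. Its diaryl ether is inert to exchange.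
- Ag2O in Et2O then oxidises only the hydroquinone ring to give 19.

## Further compounds

F1 | step 11 | 2-hydroxy-3-methoxy-5,6-bis(3-methylbut-2-en-1-yl)-4-{[2-(trimethylsilyl)ethoxy]methoxy}benzaldehyde | O=Cc1c(CC=C(C)C)c(CC=C(C)C)c(OCOCC[Si](C)(C)C)c(OC)c1O
F2 | step 11 | methyl 2,4,6-trihydroxybenzoate | COC(=O)c1c(O)cc(O)cc1O
F3 | step 11 | methyl 2-hydroxy-4,6-bis(methoxymethoxy)benzoate | COC(=O)c1c(O)cc(OCOC)cc1OCOC
F4 | step 11 | methyl 2,4-bis(methoxymethoxy)-6-{[(trifluoromethyl)sulfonyl]oxy}benzoate | COC(=O)c1c(OCOC)cc(OCOC)cc1OS(=O)(=O)C(F)(F)F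
F5 | step 11 | methyl 2-[6-formyl-2-methoxy-4,5-bis(3-methylbut-2-en-1-yl)-3-{[2-(trimethylsilyl)ethoxy]methoxy}phenoxy]-4,6-bis(methoxymethoxy)benzoate | COC(=O)c1c(OCOC)cc(OCOC)cc1Oc1c(OC)c(OCOCC[Si](C)(C)C)c(CC=C(C)C)c(CC=C(C)C)c1C=O
F6 | step 11 | methyl 2-[6-formyl-3-hydroxy-2-methoxy-4,5-bis(3-methylbut-2-en-1-yl)phenoxy]-4,6-bis(methoxymethoxy)benzoate | COC(=O)c1c(OCOC)cc(OCOC)cc1Oc1c(OC)c(O)c(CC=C(C)C)c(CC=C(C)C)c1C=O
F7 | step 3 | 2-hydroxy-3-[(3-methylbut-2-en-1-yl)oxy]-4-{[2-(trimethylsilyl)ethoxy]methoxy}benzaldehyde | O=Cc1ccc(OCOCC[Si](C)(C)C)c(OCC=C(C)C)c1O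
F8 | step 3 | 2,3-dihydroxy-6-(3-methylbut-2-en-1-yl)-4-{[2-(trimethylsilyl)ethoxy]methoxy}benzaldehyde | O=Cc1c(CC=C(C)C)cc(OCOCC[Si](C)(C)C)c(O)c1O
F9 | step 3 | 2-hydroxy-3-methoxy-6-(3-methylbut-2-en-1-yl)-4-{[2-(trimethylsilyl)ethoxy]methoxy}benzaldehyde | O=Cc1c(CC=C(C)C)cc(OCOCC[Si](C)(C)C)c(OC)c1O
F10 | step 3 | 3-methoxy-6-(3-methylbut-2-en-1-yl)-2-[(3-methylbut-2-en-1-yl)oxy]-4-{[2-(trimethylsilyl)ethoxy]methoxy}benzaldehyde | O=Cc1c(CC=C(C)C)cc(OCOCC[Si](C)(C)C)c(OC)c1OCC=C(C)C
F11 | step 9 | 2-formyl-6-methoxy-3,4-bis(3-methylbut-2-en-1-yl)-5-{[2-(trimethylsilyl)ethoxy]methoxy}phenyl trifluoromethanesulfonate | O=Cc1c(CC=C(C)C)c(CC=C(C)C)c(OCOCC[Si](C)(C)C)c(OC)c1OS(=O)(=O)C(F)(F)F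
F12 | step 9 | 2-{hydroxy[2,4,6-tris(methoxymethoxy)phenyl]methyl}-6-methoxy-3,4-bis(3-methylbut-2-en-1-yl)-5-{[2-(trimethylsilyl)ethoxy]methoxy}phenyl trifluoromethanesulfonate (racemic) | OC(c1c(OCOC)cc(OCOC)cc1OCOC)c1c(CC=C(C)C)c(CC=C(C)C)c(OCOCC[Si](C)(C)C)c(OC)c1OS(=O)(=O)C(F)(F)F
F13 | step 9 | 6-methoxy-3,4-bis(3-methylbut-2-en-1-yl)-2-[2,4,6-tris(methoxymethoxy)benzoyl]-5-{[2-(trimethylsilyl)ethoxy]methoxy}phenyl trifluoromethanesulfonate | O=C(c1c(OCOC)cc(OCOC)cc1OCOC)c1c(CC=C(C)C)c(CC=C(C)C)c(OCOCC[Si](C)(C)C)c(OC)c1OS(=O)(=O)C(F)(F)F
F14 | step 9 | 2-[2-hydroxy-4,6-bis(methoxymethoxy)benzoyl]-6-methoxy-3,4-bis(3-methylbut-2-en-1-yl)-5-{[2-(trimethylsilyl)ethoxy]methoxy}phenyl trifluoromethanesulfonate | O=C(c1c(O)cc(OCOC)cc1OCOC)c1c(CC=C(C)C)c(CC=C(C)C)c(OCOCC[Si](C)(C)C)c(OC)c1OS(=O)(=O)C(F)(F)F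
F15 | step 13 | methyl 2-[2,5-dihydroxy-6-methoxy-3,4-bis(3-methylbut-2-en-1-yl)phenoxy]-4,6-dihydroxybenzoate | COC(=O)c1c(O)cc(O)cc1Oc1c(OC)c(O)c(CC=C(C)C)c(CC=C(C)C)c1O
A1 | alternative 1 | methyl 3-[2,5-bis(tert-butyldimethylsilyloxy)-6-methoxy-3,4-bis(3-methylbut-2-en-1-yl)phenoxy]prop-2-ynoate | COC(=O)C#COc1c(OC)c(O[Si](C)(C)C(C)(C)C)c(CC=C(C)C)c(CC=C(C)C)c1O[Si](C)(C)C(C)(C)C
A2 | alternative 1 | 1-methoxy-1,3-bis(trimethylsilyloxy)buta-1,3-diene (Chan's diene) | COC(O[Si](C)(C)C)=CC(=C)O[Si](C)(C)C
A3 | alternative 1 | methyl 2-[2,5-bis(tert-butyldimethylsilyloxy)-6-methoxy-3,4-bis(3-methylbut-2-en-1-yl)phenoxy]-4,6-dihydroxybenzoate | COC(=O)c1c(O)cc(O)cc1Oc1c(OC)c(O[Si](C)(C)C(C)(C)C)c(CC=C(C)C)c(CC=C(C)C)c1O[Si](C)(C)C(C)(C)C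
A4 | alternative 2 | 3,5-bis(methoxymethoxy)-2-(trimethylsilyl)phenyl trifluoromethanesulfonate | COCOc1cc(OCOC)c([Si](C)(C)C)c(OS(=O)(=O)C(F)(F)F)c1
A5 | alternative 2 | 2,3,6-trimethoxy-4,5-bis(3-methylbut-2-en-1-yl)phenol | Oc1c(OC)c(OC)c(CC=C(C)C)c(CC=C(C)C)c1OC
A6 | alternative 2 | 2-[2,3,6-trimethoxy-4,5-bis(3-methylbut-2-en-1-yl)phenoxy]-4,6-bis(methoxymethoxy)benzoic acid | OC(=O)c1c(OCOC)cc(OCOC)cc1Oc1c(OC)c(OC)c(CC=C(C)C)c(CC=C(C)C)c1OC
A7 | alternative 3 | methyl 2,4-diacetoxy-6-[2,5-diacetoxy-3,4-bis(bromomethyl)-6-methoxyphenoxy]benzoate | COC(=O)c1c(OC(C)=O)cc(OC(C)=O)cc1Oc1c(OC)c(OC(C)=O)c(CBr)c(CBr)c1OC(C)=O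
A8 | alternative 3 | tributyl(2-methylprop-1-en-1-yl)stannane | CCCC[Sn](CCCC)(CCCC)C=C(C)C
A9 | alternative 3 | methyl 2,4-diacetoxy-6-[2,5-diacetoxy-6-methoxy-3,4-bis(3-methylbut-2-en-1-yl)phenoxy]benzoate | COC(=O)c1c(OC(C)=O)cc(OC(C)=O)cc1Oc1c(OC)c(OC(C)=O)c(CC=C(C)C)c(CC=C(C)C)c1OC(C)=O
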